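**Retrosynthetic overview**
1. Target 26 comes from diol 23 and angelic acid (both angelates last); the C3 acetate comes from enolate oxidation of ketone 19.
2. Key step: the C4–side-chain bond is made by alkoxide-directed syn conjugate addition of the complete, stereodefined alkenylmagnesium side chain (from bromide 6) to epoxyquinol 14. This one step joins the two halves and fixes C4, which then controls C3.
3. Epoxyquinol 14 is made by dearomatisation, not from carvone: 4-methoxy-3-methylphenol → iodo quinone monoketal 9 → CBS reduction (sole source of ring chirality) → hydroxyl-directed epoxidation.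
4. Bromide 6 comes from 2-bromoacrolein by Brown allylation (carbinol centre), cross-metathesis and Shi epoxidation.
5. Rings: the carbocycle is the starting arene and is never constructed; the side-chain oxirane forms in step 4 and the ring oxirane in step 8.

Assumption: ring atoms are numbered as in 7-oxabicyclo[4.1.0]heptan-2-one (C1 methyl-bearing oxirane carbon, C2 ketone, C3 acetoxy carbon, C4 side-chain carbon, C5 angelate carbon, C6 oxirane CH); 2-bromoacrolein, (+)-Ipc2B(allyl) solution and the L-fructose-derived Shi ketone are taken as catalogue items.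

**Route**

Step 1
Reactants: 1 2-bromoacrolein
Product: 3 (3R)-2-bromohexa-1,5-dien-3-ol, via diisopinocampheylborinate ester 2 (not isolated)
Conditions: (+)-Ipc2B(allyl) (from (−)-α-pinene), Et2O, −78 °C; then NaOH, H2O2, 0 °C → rt
Reagents that add atoms: (+)-B-allyldiisopinocampheylborane, C=CCB([C@H]1C[C@H]2C[C@@H]([C@@H]1C)C2(C)C)[C@H]1C[C@H]2C[C@@H]([C@@H]1C)C2(C)C
Why: Brown asymmetric allylboration, in which the (−)-α-pinene-derived reagent delivers allyl to the Re face of the aldehyde through a chair six-membered transition state, giving the (R)-carbinol (the 1-bromovinyl group takes the place that phenyl has in benzaldehyde).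

Step 2
Reactants: 3 (3R)-2-bromohexa-1,5-dien-3-ol
Product: 4 tert-butyl{[(3R)-2-bromohexa-1,5-dien-3-yl]oxy}dimethylsilane
Conditions: TBSCl, imidazole, DMF, rt
Reagents that add atoms: tert-butyldimethylsilyl chloride, CC(C)(C)[Si](C)(C)Cl
Why: Standard silyl ether formation that masks the carbinol for the later organometallic step without touching the stereocentre.

Step 3
Reactants: 4 tert-butyl{[(3R)-2-bromohexa-1,5-dien-3-yl]oxy}dimethylsilane
Product: 5 tert-butyl{[(3R)-2-bromo-6-methylhepta-1,5-dien-3-yl]oxy}dimethylsilane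
Conditions: 2-methyl-2-butene (solvent), second-generation Grubbs catalyst RuCl2(=CHPh)(PCy3)(H2IMes) (2 mol %), 40 °C, sealed tube
Reagents that add atoms: 2-methyl-2-butene, CC=C(C)C
Why: Olefin cross-metathesis converts the terminal vinyl group into the trisubstituted isopropylidene end, while the 1,1-disubstituted bromoalkene is inert to the ruthenium carbene.

Step 4
Reactants: 5 tert-butyl{[(3R)-2-bromo-6-methylhepta-1,5-dien-3-yl]oxy}dimethylsilane
Product: 6 tert-butyl({(2R)-3-bromo-1-[(2S)-3,3-dimethyloxiran-2-yl]but-3-en-2-yl}oxy)dimethylsilane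
Conditions: L-fructose-derived Shi ketone (0.3 equiv), KHSO5 (as Oxone), K2CO3, Bu4NHSO4, MeCN/CH2(OMe)2–aq Na2B4O7 buffer, 0 °C
Reagents that add atoms: potassium peroxymonosulfate, [K+].OOS(=O)(=O)[O-]
Why: Shi asymmetric epoxidation, in which the chiral dioxirane attacks only the electron-rich trisubstituted alkene through a spiro transition state; the D-fructose ketone gives (R)-epoxides from R-CH2-CH=CMe2 units, so its enantiomer sets the (S)-oxirane centre under reagent control.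

Step 5
Reactants: 7 4-methoxy-3-methylphenol
Product: 8 2-iodo-4-methoxy-5-methylphenol
Conditions: NIS, TsOH·H2O (10 mol %), MeCN, 0 °C
Reagents that add atoms: N-iodosuccinimide, O=C1CCC(=O)N1I
Why: Electrophilic aromatic iodination goes ortho to the hydroxyl (para is blocked) at the less hindered of the two ortho positions.

Step 6
Reactants: 8 2-iodo-4-methoxy-5-methylphenol
Product: 9 2-iodo-4,4-dimethoxy-5-methylcyclohexa-2,5-dien-1-one
Conditions: PhI(OAc)2, MeOH, 0 °C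
Reagents that add atoms: methanol, CO
Why: Hypervalent-iodine oxidative dearomatisation of a para-methoxyphenol in methanol gives the para-quinone monoketal.

Step 7
Reactants: 9 2-iodo-4,4-dimethoxy-5-methylcyclohexa-2,5-dien-1-one
Product: 11 (1R)-2-iodo-4,4-dimethoxy-5-methylcyclohexa-2,5-dien-1-ol, via catecholborate ester 10 (not isolated)
Conditions: (S)-Me-CBS oxazaborolidine (0.2 equiv), catecholborane, toluene, −78 °C; aq NaHCO3 work-up
Reagents that add atoms: none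
Why: Corey–Bakshi–Shibata reduction, in which the α-iodoalkenyl arm acts as the large carbonyl substituent so that hydride is delivered to one face and the (R)-carbinol results, the iodine being there to differentiate the two enone arms.

Step 8
Reactants: 11 (1R)-2-iodo-4,4-dimethoxy-5-methylcyclohexa-2,5-dien-1-ol
Product: 12 (1S,2R,6S)-3-iodo-5,5-dimethoxy-6-methyl-7-oxabicyclo[4.1.0]hept-3-en-2-ol
Conditions: VO(acac)2 (5 mol %), t-BuOOH (decane), CH2Cl2, 0 °C
Reagents that add atoms: tert-butyl hydroperoxide, CC(C)(C)OO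
Why: Hydroxyl-directed vanadium-catalysed epoxidation delivers oxygen to the electron-rich methyl-bearing alkene on the face of the allylic hydroxyl (the iodoalkene is deactivated), which sets both oxirane carbons cis to the carbinol oxygen.

Step 9
Reactants: 12 (1S,2R,6S)-3-iodo-5,5-dimethoxy-6-methyl-7-oxabicyclo[4.1.0]hept-3-en-2-ol
Product: 13 (1S,2S,6S)-5,5-dimethoxy-6-methyl-7-oxabicyclo[4.1.0]hept-3-en-2-ol
Conditions: Pd(PPh3)4 (5 mol %), Bu3SnH, THF, rt
Reagents that add atoms: none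
Why: Palladium-catalysed hydrodehalogenation (oxidative addition into the vinyl C–I bond, then hydride transfer from tin) removes the auxiliary iodine under neutral conditions without touching ketal, oxirane or stereocentres.

Step 10
Reactants: 13 (1S,2S,6S)-5,5-dimethoxy-6-methyl-7-oxabicyclo[4.1.0]hept-3-en-2-ol
Product: 14 (1S,5S,6S)-5-hydroxy-1-methyl-7-oxabicyclo[4.1.0]hept-3-en-2-one
Conditions: PPTS (0.2 equiv), acetone/H2O 10:1, rt
Reagents that add atoms: water, O
Why: Mild acid-catalysed hydrolysis of the allylic dimethyl ketal unveils the enone of the epoxyquinol while leaving the oxirane and carbinol intact.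

Step 11
Reactants: 6 tert-butyl({(2R)-3-bromo-1-[(2S)-3,3-dimethyloxiran-2-yl]but-3-en-2-yl}oxy)dimethylsilane; 14 (1S,5S,6S)-5-hydroxy-1-methyl-7-oxabicyclo[4.1.0]hept-3-en-2-one
Product: 19 (1S,4R,5S,6S)-4-{(3R)-3-[(tert-butyldimethylsilyl)oxy]-4-[(2S)-3,3-dimethyloxiran-2-yl]but-1-en-2-yl}-5-hydroxy-1-methyl-7-oxabicyclo[4.1.0]heptan-2-one, via alkenyllithium 15 (not isolated), via alkenylmagnesium bromide 16 (not isolated), via chloromagnesium alkoxide 17 (not isolated), via magnesium enolate 18 (not isolated)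
Conditions: 6 (1.5 equiv), t-BuLi (3.0 equiv), Et2O, −78 °C; MgBr2·OEt2 (1.6 equiv), −78 °C; then 14 pre-treated with t-BuMgCl (1.0 equiv) in THF, −78 → −30 °C; aq NH4Cl
Reagents that add atoms: none
Why: Alkoxide-directed (chelation-controlled, ligand-assisted) conjugate addition of a Grignard reagent to a γ-hydroxy enone, in which the magnesium alkoxide of 14 binds the alkenylmagnesium species and delivers the alkenyl group intramolecularly to the only β-carbon on the alkoxide face, so the new C4 centre is cis to the C5 oxygen and to the oxirane.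

Step 12
Reactants: 19 (1S,4R,5S,6S)-4-{(3R)-3-[(tert-butyldimethylsilyl)oxy]-4-[(2S)-3,3-dimethyloxiran-2-yl]but-1-en-2-yl}-5-hydroxy-1-methyl-7-oxabicyclo[4.1.0]heptan-2-one
Product: 21 (1S,3S,4R,5S,6S)-4-{(3R)-3-[(tert-butyldimethylsilyl)oxy]-4-[(2S)-3,3-dimethyloxiran-2-yl]but-1-en-2-yl}-3,5-dihydroxy-1-methyl-7-oxabicyclo[4.1.0]heptan-2-one, via dipotassium enolate alkoxide 20 (not isolated)
Conditions: KN(SiMe3)2 (2.2 equiv), THF, −78 °C; 2-(phenylsulfonyl)-3-phenyloxaziridine (1.3 equiv), −78 °C; aq NH4Cl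
Reagents that add atoms: 2-(phenylsulfonyl)-3-phenyloxaziridine, O=S(=O)(N1OC1c1ccccc1)c1ccccc1
Why: Davis enolate hydroxylation, in which C3 is the only enolisable position (C1 is fully substituted) and the oxaziridine attacks the enolate face opposite the adjacent C4 side chain, giving the trans equatorial 3-hydroxyl.

Step 13
Reactants: 21 (1S,3S,4R,5S,6S)-4-{(3R)-3-[(tert-butyldimethylsilyl)oxy]-4-[(2S)-3,3-dimethyloxiran-2-yl]but-1-en-2-yl}-3,5-dihydroxy-1-methyl-7-oxabicyclo[4.1.0]heptan-2-one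
Product: 22 (1S,3S,4R,5S,6S)-4-{(3R)-3-[(tert-butyldimethylsilyl)oxy]-4-[(2S)-3,3-dimethyloxiran-2-yl]but-1-en-2-yl}-5-hydroxy-1-methyl-2-oxo-7-oxabicyclo[4.1.0]heptan-3-yl acetate
Conditions: Ac2O (1.1 equiv), pyridine, CH2Cl2, −20 → 0 °C
Reagents that add atoms: acetic anhydride, CC(=O)OC(C)=O
Why: Site-selective acylation, in which the equatorial α-ketol hydroxyl at C3 reacts much faster than the axial C5 hydroxyl wedged between the oxirane and the branched side chain.

Step 14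
Reactants: 22 (1S,3S,4R,5S,6S)-4-{(3R)-3-[(tert-butyldimethylsilyl)oxy]-4-[(2S)-3,3-dimethyloxiran-2-yl]but-1-en-2-yl}-5-hydroxy-1-methyl-2-oxo-7-oxabicyclo[4.1.0]heptan-3-yl acetate
Product: 23 (1S,3S,4R,5S,6S)-4-{(3R)-4-[(2S)-3,3-dimethyloxiran-2-yl]-3-hydroxybut-1-en-2-yl}-5-hydroxy-1-methyl-2-oxo-7-oxabicyclo[4.1.0]heptan-3-yl acetate
Conditions: Bu4NF/AcOH (1:1, 3 equiv), THF, 0 °C → rt
Reagents that add atoms: none
Why: Fluoride-mediated desilylation buffered with acetic acid frees the side-chain carbinol while sparing the α-acetoxy ketone and both oxiranes.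

Step 15
Reactants: 23 (1S,3S,4R,5S,6S)-4-{(3R)-4-[(2S)-3,3-dimethyloxiran-2-yl]-3-hydroxybut-1-en-2-yl}-5-hydroxy-1-methyl-2-oxo-7-oxabicyclo[4.1.0]heptan-3-yl acetate; 24 angelic acid
Product: 26 (1S,3S,4R,5S,6S)-3-acetoxy-4-{(3R)-4-[(2S)-3,3-dimethyloxiran-2-yl]-3-[(Z)-2-methylbut-2-enoyloxy]but-1-en-2-yl}-1-methyl-2-oxo-7-oxabicyclo[4.1.0]heptan-5-yl (Z)-2-methylbut-2-enoate, via mixed anhydride 25 (not isolated)
Conditions: 24 (6 equiv), 2,4,6-trichlorobenzoyl chloride (6 equiv), Et3N (6 equiv), toluene, rt; then 23, 80 °C (no DMAP)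
Reagents that add atoms: none
Why: Yamaguchi-type mixed-anhydride esterification run without a nucleophilic catalyst acylates both hydroxyls with retention at carbon and avoids the addition–elimination pathway that turns angelate (Z) into tiglate (E).

**Compound list**
1 | 2-bromoacrolein (2-bromoprop-2-enal) | C=C(Br)C=O | starting material
2 | (3R)-2-bromohexa-1,5-dien-3-yl diisopinocampheylborinate (isopinocampheyl groups from (−)-α-pinene) | C=CC[C@@H](OB([C@H]1C[C@H]2C[C@@H]([C@@H]1C)C2(C)C)[C@H]1C[C@H]2C[C@@H]([C@@H]1C)C2(C)C)C(Br)=C | intermediate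
3 | (3R)-2-bromohexa-1,5-dien-3-ol | C=C(Br)[C@@H](CC=C)O | intermediate
4 | tert-butyl{[(3R)-2-bromohexa-1,5-dien-3-yl]oxy}dimethylsilane | C=C(Br)[C@@H](CC=C)O[Si](C)(C)C(C)(C)C | intermediate
5 | tert-butyl{[(3R)-2-bromo-6-methylhepta-1,5-dien-3-yl]oxy}dimethylsilane | C=C(Br)[C@@H](CC=C(C)C)O[Si](C)(C)C(C)(C)C | intermediate
6 | tert-butyl({(2R)-3-bromo-1-[(2S)-3,3-dimethyloxiran-2-yl]but-3-en-2-yl}oxy)dimethylsilane | C=C(Br)[C@@H](C[C@@H]1OC1(C)C)O[Si](C)(C)C(C)(C)C | intermediate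
7 | 4-methoxy-3-methylphenol | COc1ccc(O)cc1C | starting material
8 | 2-iodo-4-methoxy-5-methylphenol | Oc1cc(C)c(OC)cc1I | intermediate
9 | 2-iodo-4,4-dimethoxy-5-methylcyclohexa-2,5-dien-1-one | COC1(OC)C=C(I)C(=O)C=C1C | intermediate
10 | 2-{[(1R)-2-iodo-4,4-dimethoxy-5-methylcyclohexa-2,5-dien-1-yl]oxy}-1,3,2-benzodioxaborole | O(B1Oc2ccccc2O1)[C@H]1C(I)=CC(OC)(OC)C(C)=C1 | intermediate
11 | (1R)-2-iodo-4,4-dimethoxy-5-methylcyclohexa-2,5-dien-1-ol | O[C@H]1C(I)=CC(OC)(OC)C(C)=C1 | intermediate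
12 | (1S,2R,6S)-3-iodo-5,5-dimethoxy-6-methyl-7-oxabicyclo[4.1.0]hept-3-en-2-ol (hydroxyl cis to the oxirane oxygen) | O[C@H]1C(I)=CC(OC)(OC)[C@@]2(C)O[C@@H]12 | intermediate
13 | (1S,2S,6S)-5,5-dimethoxy-6-methyl-7-oxabicyclo[4.1.0]hept-3-en-2-ol | O[C@H]1C=CC(OC)(OC)[C@@]2(C)O[C@@H]12 | intermediate
14 | (1S,5S,6S)-5-hydroxy-1-methyl-7-oxabicyclo[4.1.0]hept-3-en-2-one (epoxyquinol, hydroxyl cis to the oxirane oxygen) | O=C1C=C[C@H](O)[C@@H]2O[C@]12C | intermediate
15 | {(3R)-3-[(tert-butyldimethylsilyl)oxy]-4-[(2S)-3,3-dimethyloxiran-2-yl]but-1-en-2-yl}lithium | [Li]C(=C)[C@@H](C[C@@H]1OC1(C)C)O[Si](C)(C)C(C)(C)C | intermediate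
16 | {(3R)-3-[(tert-butyldimethylsilyl)oxy]-4-[(2S)-3,3-dimethyloxiran-2-yl]but-1-en-2-yl}magnesium bromide | Br[Mg]C(=C)[C@@H](C[C@@H]1OC1(C)C)O[Si](C)(C)C(C)(C)C | intermediate
17 | chloromagnesium alkoxide of 14 | O=C1C=C[C@H](O[Mg]Cl)[C@@H]2O[C@]12C | intermediate
18 | magnesium enolate of 19 (C2 enolate O–MgBr, C5 O–MgCl) | C=C([C@@H]1[C@H](O[Mg]Cl)[C@@H]2O[C@]2(C)C(O[Mg]Br)=C1)[C@@H](C[C@@H]1OC1(C)C)O[Si](C)(C)C(C)(C)C | intermediate
19 | (1S,4R,5S,6S)-4-{(3R)-3-[(tert-butyldimethylsilyl)oxy]-4-[(2S)-3,3-dimethyloxiran-2-yl]but-1-en-2-yl}-5-hydroxy-1-methyl-7-oxabicyclo[4.1.0]heptan-2-one | C=C([C@@H]1[C@H](O)[C@@H]2O[C@]2(C)C(=O)C1)[C@@H](C[C@@H]1OC1(C)C)O[Si](C)(C)C(C)(C)C | intermediate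
20 | dipotassium C2(C3)-enolate C5-alkoxide of 19 | [K+].[K+].C=C([C@@H]1[C@H]([O-])[C@@H]2O[C@]2(C)C([O-])=C1)[C@@H](C[C@@H]1OC1(C)C)O[Si](C)(C)C(C)(C)C | intermediate
21 | (1S,3S,4R,5S,6S)-4-{(3R)-3-[(tert-butyldimethylsilyl)oxy]-4-[(2S)-3,3-dimethyloxiran-2-yl]but-1-en-2-yl}-3,5-dihydroxy-1-methyl-7-oxabicyclo[4.1.0]heptan-2-one | C=C([C@@H]1[C@H](O)[C@@H]2O[C@]2(C)C(=O)[C@H]1O)[C@@H](C[C@@H]1OC1(C)C)O[Si](C)(C)C(C)(C)C | intermediate
22 | (1S,3S,4R,5S,6S)-4-{(3R)-3-[(tert-butyldimethylsilyl)oxy]-4-[(2S)-3,3-dimethyloxiran-2-yl]but-1-en-2-yl}-5-hydroxy-1-methyl-2-oxo-7-oxabicyclo[4.1.0]heptan-3-yl acetate | C=C([C@@H]1[C@H](O)[C@@H]2O[C@]2(C)C(=O)[C@H]1OC(C)=O)[C@@H](C[C@@H]1OC1(C)C)O[Si](C)(C)C(C)(C)C | intermediate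
23 | (1S,3S,4R,5S,6S)-4-{(3R)-4-[(2S)-3,3-dimethyloxiran-2-yl]-3-hydroxybut-1-en-2-yl}-5-hydroxy-1-methyl-2-oxo-7-oxabicyclo[4.1.0]heptan-3-yl acetate | C=C([C@@H]1[C@H](O)[C@@H]2O[C@]2(C)C(=O)[C@H]1OC(C)=O)[C@@H](C[C@@H]1OC1(C)C)O | intermediate
24 | angelic acid ((Z)-2-methylbut-2-enoic acid) | C/C=C(/C)C(=O)O | starting material
25 | (Z)-2-methylbut-2-enoic 2,4,6-trichlorobenzoic anhydride | C/C=C(/C)C(=O)OC(=O)c1c(Cl)cc(Cl)cc1Cl | intermediate
26 | (1S,3S,4R,5S,6S)-3-acetoxy-4-{(3R)-4-[(2S)-3,3-dimethyloxiran-2-yl]-3-[(Z)-2-methylbut-2-enoyloxy]but-1-en-2-yl}-1-methyl-2-oxo-7-oxabicyclo[4.1.0]heptan-5-yl (Z)-2-methylbut-2-enoate (CNP0407453.2) | C=C([C@@H]1[C@H](OC(=O)/C(C)=C\C)[C@@H]2O[C@]2(C)C(=O)[C@H]1OC(C)=O)[C@@H](C[C@@H]1OC1(C)C)OC(=O)/C(C)=C\C | target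

**Totals and risk**

Total step count: 15. Longest linear sequence: 11 steps (7 → 26, steps 5–15); the side-chain branch (1 → 6) is 4 steps.

Three steps most likely to fail:

Step 11 (directed conjugate addition). The Grignard reagent may add 1,2 to the epoxy ketone, or add from the face opposite the alkoxide. The fallback makes the same C–C bond as an sp2–sp2 coupling before the ketone exists and sets C4 afterwards with hydride. It sets out from iodide 12 and uses alkenyllithium 15. Transmetalation of 15 with ZnCl2 gives {(3R)-3-[(tert-butyldimethylsilyl)oxy]-4-[(2S)-3,3-dimethyloxiran-2-yl]but-1-en-2-yl}zinc chloride F1. Negishi coupling of F1 with 12 (Pd(PPh3)4, THF, rt) gives the 1,3-diene ketal F2. Ketal hydrolysis (PPTS, acetone/H2O) gives the dienone F3. Conjugate reduction of F3 with Stryker's reagent [(Ph3P)CuH]6 (toluene, wet, rt) should deliver hydride to C4 from the face opposite the C5 hydroxyl and the oxirane, which pushes the side chain cis to both. The fallback comes back to the route at ketone 19.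

Step 13 (selective mono-acetylation). The C5 hydroxyl may compete, or acetyl may migrate. The fallback introduces the acetoxy group as an electrophile while O5 is masked. It sets out from ketone 19. KN(SiMe3)2 and Me3SiCl (THF, −78 °C) give the C5 trimethylsilyl ether / C2–C3 trimethylsilyl enol ether F4. Pb(OAc)4 in CH2Cl2 at −40 °C acetoxylates the enol ether from the face opposite the side chain to give the α-acetoxy ketone F5. Citric acid in MeOH at 0 °C removes the trimethylsilyl ether. The fallback comes back to the route at acetate 22.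

Step 15 (double angeloylation). The hindered axial C5 hydroxyl may not acylate, or the angelate may isomerise to tiglate at 80 °C. The fallback builds the Z-olefin after acylation. It sets out from diol 23. Esterification with 2-[bis(2-methylphenoxy)phosphoryl]propanoic acid (DCC, DMAP, CH2Cl2) gives the bis(phosphonopropionate) F6. A Z-selective Horner–Wadsworth–Emmons reaction of F6 with acetaldehyde (Ando variant; NaI, DBU, THF, −78 → 0 °C) forms both (Z)-2-methylbut-2-enoates. The fallback comes back to the route at target 26.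

Further compounds
F1 | step 11 | {(3R)-3-[(tert-butyldimethylsilyl)oxy]-4-[(2S)-3,3-dimethyloxiran-2-yl]but-1-en-2-yl}zinc chloride | Cl[Zn]C(=C)[C@@H](C[C@@H]1OC1(C)C)O[Si](C)(C)C(C)(C)C
F2 | step 11 | (1S,2S,6S)-3-{(3R)-3-[(tert-butyldimethylsilyl)oxy]-4-[(2S)-3,3-dimethyloxiran-2-yl]but-1-en-2-yl}-5,5-dimethoxy-6-methyl-7-oxabicyclo[4.1.0]hept-3-en-2-ol | O[C@H]1C(C(=C)[C@@H](C[C@@H]2OC2(C)C)O[Si](C)(C)C(C)(C)C)=CC(OC)(OC)[C@@]2(C)O[C@@H]12
F3 | step 11 | (1S,5S,6S)-4-{(3R)-3-[(tert-butyldimethylsilyl)oxy]-4-[(2S)-3,3-dimethyloxiran-2-yl]but-1-en-2-yl}-5-hydroxy-1-methyl-7-oxabicyclo[4.1.0]hept-3-en-2-one | O=C1C=C(C(=C)[C@@H](C[C@@H]2OC2(C)C)O[Si](C)(C)C(C)(C)C)[C@H](O)[C@@H]2O[C@]12C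
F4 | step 13 | (1S,4R,5S,6S)-4-{(3R)-3-[(tert-butyldimethylsilyl)oxy]-4-[(2S)-3,3-dimethyloxiran-2-yl]but-1-en-2-yl}-1-methyl-2,5-bis[(trimethylsilyl)oxy]-7-oxabicyclo[4.1.0]hept-2-ene | C=C([C@@H]1[C@H](O[Si](C)(C)C)[C@@H]2O[C@]2(C)C(O[Si](C)(C)C)=C1)[C@@H](C[C@@H]1OC1(C)C)O[Si](C)(C)C(C)(C)C
F5 | step 13 | (1S,3S,4S,5S,6S)-4-{(3R)-3-[(tert-butyldimethylsilyl)oxy]-4-[(2S)-3,3-dimethyloxiran-2-yl]but-1-en-2-yl}-1-methyl-2-oxo-5-[(trimethylsilyl)oxy]-7-oxabicyclo[4.1.0]heptan-3-yl acetate (same geometry as 22; the C4 descriptor changes only because of the silyl group) | C=C([C@@H]1[C@H](O[Si](C)(C)C)[C@@H]2O[C@]2(C)C(=O)[C@H]1OC(C)=O)[C@@H](C[C@@H]1OC1(C)C)O[Si](C)(C)C(C)(C)C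
F6 | step 15 | (1S,3S,4R,5S,6S)-3-acetoxy-4-{(3R)-3-({2-[bis(2-methylphenoxy)phosphoryl]propanoyl}oxy)-4-[(2S)-3,3-dimethyloxiran-2-yl]but-1-en-2-yl}-1-methyl-2-oxo-7-oxabicyclo[4.1.0]heptan-5-yl 2-[bis(2-methylphenoxy)phosphoryl]propanoate (mixture at the two phosphonate α-carbons) | C=C([C@@H]1[C@H](OC(=O)C(C)P(=O)(Oc2ccccc2C)Oc2ccccc2C)[C@@H]2O[C@]2(C)C(=O)[C@H]1OC(C)=O)[C@@H](C[C@@H]1OC1(C)C)OC(=O)C(C)P(=O)(Oc1ccccc1C)Oc1ccccc1C
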